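**Retrosynthetic overview**

1. The route rests on the oxolane ring (O1, C2, C3, C4, C5): the aryl groups on C2 and C5 are cis, the CH2OH arms on C3 (C9) and C4 (C9') are trans, the C4 arm is trans to the C5 aryl, and only the cis relation between the C2 aryl and the C3 arm is contra-thermodynamic.
2. End game: target ⇐ hydrogenolysis of three benzyl ethers ⇐ LiAlH4 reduction of a C4 ester ⇐ dealkoxycarbonylation and equilibration of a C4 geminal diester.
3. Key disconnection O1–C2 and C4–C5: the only ring is closed by a Lewis-acid [3+2] annulation of a trans-2-aryl-3-(benzyloxymethyl)cyclopropane-1,1-diester with 4-benzyloxy-3,5-dimethoxybenzaldehyde; inversion at C2 turns trans (cyclopropane) into cis (oxolane).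
4. The cyclopropane (C2 and C3 as one enantiomer) comes from an aminocatalytic Michael/alkylation of O-benzylsinapaldehyde with dimethyl bromomalonate, then aldehyde reduction and O-benzylation; both aryl units come from syringaldehyde.

Key step: step 6

Remark on numbering: C2 is the aryl-bearing ring carbon cis to its neighbouring arm, C5 the one trans to its neighbouring arm; in this numbering the target is (2S,3S,4S,5R), and the systematic names below use their own locants.

Assumption: the facial sense of the amine catalyst in step 3 is taken from the usual steric-shielding model of diarylprolinol silyl ethers, so the (R)-amine is chosen; were the sense opposite, the (S)-amine would be used with no other change.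

**Route**

Step 1
Reactants: 1 syringaldehyde
Product: 2 4-(benzyloxy)-3,5-dimethoxybenzaldehyde
Conditions: BnBr, K2CO3, DMF, 60 °C
Reagents that add atoms: benzyl bromide, BrCc1ccccc1
Why: Williamson ether synthesis, in which the potassium phenoxide of 1 is alkylated by SN2 at the benzylic bromide while the aldehyde is inert to carbonate, and no stereocentre is involved.

Step 2
Reactants: 2 4-(benzyloxy)-3,5-dimethoxybenzaldehyde; 3 (triphenylphosphoranylidene)acetaldehyde
Product: 4 (E)-3-[4-(benzyloxy)-3,5-dimethoxyphenyl]prop-2-enal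
Conditions: toluene, 90 °C
Reagents that add atoms: none
Why: Wittig olefination with the formyl-stabilised ylide should give the (E)-enal, the ylide being kept near one equivalent so that the product enal is not homologated a second time.

Step 3
Reactants: 4 (E)-3-[4-(benzyloxy)-3,5-dimethoxyphenyl]prop-2-enal; 5 dimethyl 2-bromomalonate
Product: 6 dimethyl (2R,3S)-2-[4-(benzyloxy)-3,5-dimethoxyphenyl]-3-formylcyclopropane-1,1-dicarboxylate (aryl and formyl trans)
Conditions: (R)-α,α-diphenylprolinol trimethylsilyl ether (20 mol %), 2,6-lutidine (1.1 equiv), CH2Cl2, 0 °C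
Reagents that add atoms: none
Why: Aminocatalytic Michael-initiated ring closure, in which the bromomalonate adds to the β-carbon of the (E)-iminium ion on the face not shielded by the diphenyl(trimethylsilyloxy)methyl group of the (R)-amine (setting the aryl carbon as R) and the resulting enamine displaces bromide in a 3-exo-tet alkylation that places the formyl group trans to the aryl group (setting the second ring carbon as S).

Step 4
Reactants: 6 dimethyl (2R,3S)-2-[4-(benzyloxy)-3,5-dimethoxyphenyl]-3-formylcyclopropane-1,1-dicarboxylate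
Product: 7 dimethyl (2R,3S)-2-[4-(benzyloxy)-3,5-dimethoxyphenyl]-3-(hydroxymethyl)cyclopropane-1,1-dicarboxylate
Conditions: NaBH4, MeOH/CH2Cl2, −20 °C
Reagents that add atoms: none
Why: Chemoselective borohydride reduction of the aldehyde leaves the malonate esters and both ring stereocentres untouched, the low temperature and a buffered quench keeping the new alcohol from lactonising onto the cis ester.

Step 5
Reactants: 7 dimethyl (2R,3S)-2-[4-(benzyloxy)-3,5-dimethoxyphenyl]-3-(hydroxymethyl)cyclopropane-1,1-dicarboxylate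
Product: 8 dimethyl (2R,3S)-2-[4-(benzyloxy)-3,5-dimethoxyphenyl]-3-[(benzyloxy)methyl]cyclopropane-1,1-dicarboxylate (aryl and benzyloxymethyl trans)
Conditions: BnOC(=NH)CCl3, TfOH (5 mol %), CH2Cl2/cyclohexane, 0 °C
Reagents that add atoms: benzyl 2,2,2-trichloroacetimidate, N=C(OCc1ccccc1)C(Cl)(Cl)Cl
Why: Acid-catalysed O-benzylation with the trichloroacetimidate transfers benzyl to the neutral alcohol and so avoids the alkoxide that would lactonise onto the cis ester, while the basic imidate buffers the catalytic acid so that the cyclopropane and its two stereocentres should stay intact.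

Step 6
Reactants: 8 dimethyl (2R,3S)-2-[4-(benzyloxy)-3,5-dimethoxyphenyl]-3-[(benzyloxy)methyl]cyclopropane-1,1-dicarboxylate; 2 4-(benzyloxy)-3,5-dimethoxybenzaldehyde
Product: 9 dimethyl (2S,4S,5S)-2,5-bis[4-(benzyloxy)-3,5-dimethoxyphenyl]-4-[(benzyloxy)methyl]oxolane-3,3-dicarboxylate (aryls 2,5-cis, benzyloxymethyl cis to its neighbouring aryl; in target numbering the geminal diester is on C4 and the benzyloxymethyl on C3)
Conditions: 2 (3 equiv), Sn(OTf)2 (10 mol %), CH2Cl2, rt
Reagents that add atoms: none
Why: Sn(OTf)2 chelates the geminal diester of 8 and polarises the bond between the malonate carbon and the benzylic carbon; the carbonyl oxygen of 2 then displaces the malonate carbon at the benzylic carbon in an SN2-like step (O1–C2, inversion), and the tight oxocarbenium/tin malonate ion pair collapses by attack of the malonate carbon on the oxocarbenium carbon (C4–C5). The closest known reaction type is the Lewis-acid-catalysed [3+2] annulation of 2-arylcyclopropane-1,1-diesters, 2,3-disubstituted ones included, with aldehydes to give 2,5-cis-tetrahydrofurans. The oxolane is closed in the second event as a 5-endo-trig, aldol-type addition of the exocyclic malonate enolate to the endocyclic C5=O1 oxocarbenium bond, which is viable because the cationic acceptor is highly electrophilic and the envelope keeps the orbitals aligned. C2 is controlled by the stored configuration of the cyclopropane, since backside entry of oxygen converts the trans aryl/benzyloxymethyl pair into the cis C2/C3 pair while C3 is carried through unchanged, and C5 is controlled by the envelope transition state with both aryl groups pseudo-equatorial, which should give the 2,5-cis ring. The step needs clean inversion without a free benzylic cation and cis delivery of the second aryl; the first is secured by the only moderate donor strength of the aryl group, whose para oxygen is twisted out of conjugation by the two flanking methoxy groups, the second by the compact ion pair, and the non-nucleophilic triflate counter-ion should leave the three benzyl ethers alone.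

Step 7
Reactants: 9 dimethyl (2S,4S,5S)-2,5-bis[4-(benzyloxy)-3,5-dimethoxyphenyl]-4-[(benzyloxy)methyl]oxolane-3,3-dicarboxylate
Product: 11 methyl (2R,3R,4S,5S)-2,5-bis[4-(benzyloxy)-3,5-dimethoxyphenyl]-4-[(benzyloxy)methyl]oxolane-3-carboxylate (ester trans to both neighbours), via C4-epimeric monoester 10 (not isolated)
Conditions: LiCl, H2O, DMSO, 150 °C; then NaOMe (0.2 equiv), MeOH, 50 °C
Reagents that add atoms: none
Why: Krapcho dealkoxycarbonylation (chloride demethylates one ester, the carboxylate loses CO2 and the ester enolate is protonated) followed by methoxide-mediated epimerisation puts the remaining C4 ester trans to both the C3 benzyloxymethyl group and the C5 aryl group under thermodynamic control, E1cB loss of the ring oxygen being disfavoured because the C5–O1 bond lies near the nodal plane of the C4 enolate (the reverse of a 5-endo-trig closure).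

Step 8
Reactants: 11 methyl (2R,3R,4S,5S)-2,5-bis[4-(benzyloxy)-3,5-dimethoxyphenyl]-4-[(benzyloxy)methyl]oxolane-3-carboxylate
Product: 12 {(2R,3S,4S,5S)-2,5-bis[4-(benzyloxy)-3,5-dimethoxyphenyl]-4-[(benzyloxy)methyl]oxolan-3-yl}methanol
Conditions: LiAlH4, THF, 0 °C
Reagents that add atoms: none
Why: Hydride reduction of the ester to the primary alcohol is faster than enolisation, so C4 keeps its configuration, and the benzyl ethers and the oxolane are inert to LiAlH4.

Step 9
Reactants: 12 {(2R,3S,4S,5S)-2,5-bis[4-(benzyloxy)-3,5-dimethoxyphenyl]-4-[(benzyloxy)methyl]oxolan-3-yl}methanol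
Product: 13 [(2S,3S,4S,5R)-2,5-bis(4-hydroxy-3,5-dimethoxyphenyl)oxolane-3,4-diyl]dimethanol (CNP0170897.4)
Conditions: H2 (1 atm), Pd/C, EtOAc/EtOH, rt
Reagents that add atoms: none
Why: Catalytic hydrogenolysis cleaves the two aryl benzyl ethers and the primary alkyl benzyl ether, whereas the hindered secondary ring C2–O1 and C5–O1 bonds should react far more slowly under neutral conditions, so no stereocentre is touched.

**Compound list**

1 | syringaldehyde (4-hydroxy-3,5-dimethoxybenzaldehyde) | COc1cc(C=O)cc(OC)c1O | starting material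
2 | 4-(benzyloxy)-3,5-dimethoxybenzaldehyde | COc1cc(C=O)cc(OC)c1OCc1ccccc1 | intermediate
3 | (triphenylphosphoranylidene)acetaldehyde | O=CC=P(c1ccccc1)(c1ccccc1)c1ccccc1 | starting material
4 | (E)-3-[4-(benzyloxy)-3,5-dimethoxyphenyl]prop-2-enal | COc1cc(/C=C/C=O)cc(OC)c1OCc1ccccc1 | intermediate
5 | dimethyl 2-bromomalonate | COC(=O)C(Br)C(=O)OC | starting material
6 | dimethyl (2R,3S)-2-[4-(benzyloxy)-3,5-dimethoxyphenyl]-3-formylcyclopropane-1,1-dicarboxylate | COc1cc([C@H]2[C@H](C=O)C2(C(=O)OC)C(=O)OC)cc(OC)c1OCc1ccccc1 | intermediate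
7 | dimethyl (2R,3S)-2-[4-(benzyloxy)-3,5-dimethoxyphenyl]-3-(hydroxymethyl)cyclopropane-1,1-dicarboxylate | COc1cc([C@H]2[C@H](CO)C2(C(=O)OC)C(=O)OC)cc(OC)c1OCc1ccccc1 | intermediate
8 | dimethyl (2R,3S)-2-[4-(benzyloxy)-3,5-dimethoxyphenyl]-3-[(benzyloxy)methyl]cyclopropane-1,1-dicarboxylate | COc1cc([C@H]2[C@H](COCc3ccccc3)C2(C(=O)OC)C(=O)OC)cc(OC)c1OCc1ccccc1 | intermediate
9 | dimethyl (2S,4S,5S)-2,5-bis[4-(benzyloxy)-3,5-dimethoxyphenyl]-4-[(benzyloxy)methyl]oxolane-3,3-dicarboxylate | COc1cc([C@H]2O[C@@H](c3cc(OC)c(OCc4ccccc4)c(OC)c3)C(C(=O)OC)(C(=O)OC)[C@H]2COCc2ccccc2)cc(OC)c1OCc1ccccc1 | intermediate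
10 | methyl (2R,3S,4S,5S)-2,5-bis[4-(benzyloxy)-3,5-dimethoxyphenyl]-4-[(benzyloxy)methyl]oxolane-3-carboxylate (ester cis to both neighbours) | COc1cc([C@H]2O[C@@H](c3cc(OC)c(OCc4ccccc4)c(OC)c3)[C@@H](C(=O)OC)[C@H]2COCc2ccccc2)cc(OC)c1OCc1ccccc1 | intermediate (not isolated)
11 | methyl (2R,3R,4S,5S)-2,5-bis[4-(benzyloxy)-3,5-dimethoxyphenyl]-4-[(benzyloxy)methyl]oxolane-3-carboxylate | COc1cc([C@H]2O[C@@H](c3cc(OC)c(OCc4ccccc4)c(OC)c3)[C@H](C(=O)OC)[C@H]2COCc2ccccc2)cc(OC)c1OCc1ccccc1 | intermediate
12 | {(2R,3S,4S,5S)-2,5-bis[4-(benzyloxy)-3,5-dimethoxyphenyl]-4-[(benzyloxy)methyl]oxolan-3-yl}methanol | COc1cc([C@H]2O[C@@H](c3cc(OC)c(OCc4ccccc4)c(OC)c3)[C@H](CO)[C@H]2COCc2ccccc2)cc(OC)c1OCc1ccccc1 | intermediate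
13 | [(2S,3S,4S,5R)-2,5-bis(4-hydroxy-3,5-dimethoxyphenyl)oxolane-3,4-diyl]dimethanol | COc1cc([C@H]2O[C@@H](c3cc(OC)c(O)c(OC)c3)[C@H](CO)[C@H]2CO)cc(OC)c1O | target

**Step count**

Total steps: 9. Longest linear sequence: 9 (1 → 2 → 4 → 6 → 7 → 8 → 9 → 11 → 12 → 13; aldehyde 2 enters a second time in step 6).

**Steps most likely to fail**

Step 6. The SN2 opening of the 2,3-disubstituted cyclopropane may be too slow under the mild triflate Lewis acid. A harder halide Lewis acid would then be needed, and under it the crowded benzyl ether para to the acid-bound formyl group of the aldehyde partner would be stripped and the catalyst consumed. The fallback redesigns the aldehyde partner; it sets out from 1 and 8 and comes back at 9. Syringaldehyde 1 would be acetylated (Ac2O, pyridine, rt) to 4-formyl-2,6-dimethoxyphenyl acetate F1, whose ester-masked phenol cannot give up a benzyl cation. F1 would be annulated with 8 under AlCl3 (20 mol %) in CH2Cl2 at rt, where the benzyl ethers of 8 have no para carbonyl to activate their cleavage, to give dimethyl (2S,4S,5S)-2-(4-acetoxy-3,5-dimethoxyphenyl)-5-[4-(benzyloxy)-3,5-dimethoxyphenyl]-4-[(benzyloxy)methyl]oxolane-3,3-dicarboxylate F2. Methanolysis (K2CO3, MeOH, rt) should free dimethyl (2S,4S,5S)-5-[4-(benzyloxy)-3,5-dimethoxyphenyl]-4-[(benzyloxy)methyl]-2-(4-hydroxy-3,5-dimethoxyphenyl)oxolane-3,3-dicarboxylate F3, and benzylation (BnBr, K2CO3, DMF) would return 9.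

Step 7. At 150 °C the C4 ester enolate may expel the ring oxygen from C5 (ring opening), or demethylation at the hindered quaternary malonate may stall. The fallback replaces the halide-induced dealkoxycarbonylation by decarboxylation of the free malonic acid through its neutral enol at lower temperature; it sets out from 9 and comes back at 11. Saponification of both esters (KOH, MeOH/THF/H2O, 60 °C) would give (2S,4S,5S)-2,5-bis[4-(benzyloxy)-3,5-dimethoxyphenyl]-4-[(benzyloxy)methyl]oxolane-3,3-dicarboxylic acid F4. Heating in pyridine at 100 °C would give 2,5-bis[4-(benzyloxy)-3,5-dimethoxyphenyl]-4-[(benzyloxy)methyl]oxolane-3-carboxylic acid F5 as a mixture of C4 epimers. Esterification (MeI, K2CO3, DMF) would give the mixture of 10 and 11, which NaOMe in MeOH at 50 °C should converge to 11.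

Step 5. Under acid the alcohol may lactonise onto the cis ester, or the cyclopropane may be opened by protonation before benzyl transfer is complete. The fallback installs the benzyl ether before the three-membered ring exists; it sets out from 4 and comes back at 8. Luche reduction (NaBH4, CeCl3·7H2O, MeOH, 0 °C) would give (E)-3-[4-(benzyloxy)-3,5-dimethoxyphenyl]prop-2-en-1-ol F6, and Williamson benzylation (NaH, BnBr, THF) would give 2-(benzyloxy)-5-[(E)-3-(benzyloxy)prop-1-en-1-yl]-1,3-dimethoxybenzene F7. Copper-catalysed carbene transfer to F7 from bis(methoxycarbonyl)(phenyliodonio)methanide F8 (made from dimethyl malonate, PhI(OAc)2 and KOH) with CuOTf (monovalent copper) and a chiral bis(oxazoline) ligand in CH2Cl2 would then give 8. The (E)-alkene geometry gives the trans ring directly. The ligand enantiomer would be chosen by a short screen, and the enantiomeric purity raised by crystallisation or chiral-phase chromatography if needed.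

**Further compounds**

F1 | step 6 | 4-formyl-2,6-dimethoxyphenyl acetate | COc1cc(C=O)cc(OC)c1OC(C)=O
F2 | step 6 | dimethyl (2S,4S,5S)-2-(4-acetoxy-3,5-dimethoxyphenyl)-5-[4-(benzyloxy)-3,5-dimethoxyphenyl]-4-[(benzyloxy)methyl]oxolane-3,3-dicarboxylate | COc1cc([C@H]2O[C@@H](c3cc(OC)c(OC(C)=O)c(OC)c3)C(C(=O)OC)(C(=O)OC)[C@H]2COCc2ccccc2)cc(OC)c1OCc1ccccc1
F3 | step 6 | dimethyl (2S,4S,5S)-5-[4-(benzyloxy)-3,5-dimethoxyphenyl]-4-[(benzyloxy)methyl]-2-(4-hydroxy-3,5-dimethoxyphenyl)oxolane-3,3-dicarboxylate | COc1cc([C@H]2O[C@@H](c3cc(OC)c(O)c(OC)c3)C(C(=O)OC)(C(=O)OC)[C@H]2COCc2ccccc2)cc(OC)c1OCc1ccccc1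
F4 | step 7 | (2S,4S,5S)-2,5-bis[4-(benzyloxy)-3,5-dimethoxyphenyl]-4-[(benzyloxy)methyl]oxolane-3,3-dicarboxylic acid | COc1cc([C@H]2O[C@@H](c3cc(OC)c(OCc4ccccc4)c(OC)c3)C(C(=O)O)(C(=O)O)[C@H]2COCc2ccccc2)cc(OC)c1OCc1ccccc1
F5 | step 7 | (2R,4S,5S)-2,5-bis[4-(benzyloxy)-3,5-dimethoxyphenyl]-4-[(benzyloxy)methyl]oxolane-3-carboxylic acid, mixture of C3 epimers (C4 in target numbering, left open in the SMILES) | COc1cc([C@H]2O[C@@H](c3cc(OC)c(OCc4ccccc4)c(OC)c3)C(C(=O)O)[C@H]2COCc2ccccc2)cc(OC)c1OCc1ccccc1
F6 | step 5 | (E)-3-[4-(benzyloxy)-3,5-dimethoxyphenyl]prop-2-en-1-ol | COc1cc(/C=C/CO)cc(OC)c1OCc1ccccc1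
F7 | step 5 | 2-(benzyloxy)-5-[(E)-3-(benzyloxy)prop-1-en-1-yl]-1,3-dimethoxybenzene | COc1cc(/C=C/COCc2ccccc2)cc(OC)c1OCc1ccccc1
F8 | step 5 | bis(methoxycarbonyl)(phenyliodonio)methanide | COC(=O)[C-](C(=O)OC)[I+]c1ccccc1
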